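## Analysis of the target

The target is a germacranolide: a ten-membered carbocycle (C1–C10, germacrane numbering) fused trans at C6–C7 to an α-methylene-γ-butyrolactone (lactone oxygen on C6, carbonyl C12, exocyclic methylene on C11). The ring carries a Z-trisubstituted alkene at C4=C5 and a trisubstituted oxirane across C1–C10, with the methyl group on C10. At C8 it carries the ester of (2S,3S)-2,3-epoxy-2-methylbutanoic acid. Five ring stereocentres (1R, 6R, 7R, 8R, 10R) and two in the side chain must be set. C6/C7 is a syn-aldol pair that gives the trans lactone, O6 and O8 are 1,3-anti across C7, and the oxirane is trans (C2 and C9 on opposite faces). The sensitive groups are the α-methylene lactone (Michael acceptor), the two oxiranes (acid, and in the medium ring transannular attack by C4=C5) and the allylic C6–O bond. The difficulty is closing a strained ten-membered ring and installing an oxirane whose configuration does not depend on the conformation of that ring. The strategy rests on one feature: C10 is β to the C8 oxygen across C9, an aldol relationship, and C1 can carry a leaving group. A C8 ketone enolate adding through C9 to a C10 methyl ketone with a C1 chloride therefore makes the ring bond C9–C10 and then the oxirane.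

## Retrosynthetic reasoning

**C11 methylene.** The exocyclic C=C of 39 is removed first, so that the Michael acceptor exists only in the last step. It comes from ester 35 by a Mannich reaction on lactone enolate 36 and elimination through 37 and 38. The C8 acyl group has no α-hydrogen, so it can stay in place during the enolate step and no separate protecting group is needed at O8.

**C8–O acyl bond.** Cutting the ester gives hydroxy lactone 29 and acid 33. The bond is hindered on both sides, so the forward step uses the mixed anhydride 34. Acid 33 goes back through epoxy alcohol 32 and allylic alcohol 31 to angelic acid 30; the Z alkene of 30 fixes the relative and a Sharpless epoxidation the absolute configuration.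

**C8 carbinol and lactone C–O bond.** Alcohol 29 comes from ketone 28, and lactone 28 from the silyl ether/methyl ester 26 through hydroxy ester 27. The order matters: C12 is γ to both O6 and O8, so the lactone is closed while C8 is still a ketone and only O6 can attack. The forward reduction must then deliver hydride to the face that gives 8R, which is the Felkin–Anh face with respect to C7.

**C9–C10 and O–C1 (key disconnection).** The ring of 26 is opened at C9–C10 and the oxirane at O–C1, which leads to the open-chain bromomethyl ketone/α-chloro methyl ketone 23. No other cut removes the ring, the quaternary C10–O centre and the oxirane at once, and none places control of both oxirane centres in a single open-chain stereocentre (C1). The forward reaction has to generate an enolate at C9 only, add it to the C10 ketone within the molecule, and let the C10 alkoxide displace chloride at C1.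

**The two halo ketones of 23.** Neither halo ketone survives the making of the other, so they are unmasked late and in order. The C10 ketone comes last by oxidation of carbinol 22. That carbinol is a silyl ether in 21 while the bromomethyl ketone is made from Weinreb amide 20 by a one-carbon homologation. Amide 20 comes from acid 19, and 19 from imide 17 via peroxy acid 18.

**C6–C7.** Silyl ether 17 is the protected form of the syn-aldol adduct 16, which is cut at C6–C7 into imide 14 and Z-enal 11. This one bond sets both C6 and C7 from the auxiliary, and the succinate unit of 14 brings C11 and C12 at the right oxidation level. Imide 14 comes from oxazolidinone 12 and acid chloride 13.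

**The enal.** Enal 11 comes by formylation of vinyllithium 10 from Z-iodide 9. The C1 chloride is traced through chlorohydrin 8 to chloro aldehyde 7 and aldehyde 6, where an enamine-catalysed chlorination sets it. Iodide 5, the acetal of 6, is cut at C3–C4 into Grignard reagent 3 (from chloride 1) and propyne 2 via alkenylcopper 4. Syn-carbometalation fixes the Z geometry, and the chain between C4 and the aldehyde carbon counts four carbons (C3, C2, C1, C10), which is why 1 is the chloropropyl dioxolane.

## Alternatives that were turned down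

**Alternative 1: three-component chain assembly around propyne.**
- Disconnection: C3–C4 and C5–C6 of the open chain; ring closure is left for a later C8–C9 alkylation.
- Forward key step: alkylcopper A3 adds syn across propyne 2, and the resulting Z-alkenylcopper adds to aldehyde A2 to give dienol A1.
- For: it is convergent, uses only known reaction types, and sets the Z alkene by the same syn-carbocupration that the chosen route uses. On precedent it is the stronger proposal.
- Against: alkenylcopper reagents add poorly to aldehydes. C6 would be set only by substrate control from an α-dithianyl aldehyde that epimerises easily. The step closes no ring, so it leaves the macrocyclisation, dithiane removal, two oxidation-state changes (C9, C12) and an epoxidation that must distinguish C1=C10 from C4=C5 and choose a face.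
- Comparison: the chosen strategy sets C6/C7 with an auxiliary and makes ring, oxirane and both oxirane centres in one step, at the price of one unprecedented operation.

**Alternative 2: lactone by cyclocarbonylation.**
- Disconnection: O–C12 and C12–C11 of the lactone.
- Forward key step: ring alkynol A5, with trans hydroxyl and ethynyl groups, is carbonylated (PdCl2(PPh3)2, SnCl2, CO) to methylene lactone A4.
- For: the whole α-methylene lactone is made in one catalytic step without enolate chemistry. On this point it is stronger than the two-step Mannich sequence used here.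
- Against: it presupposes the ten-membered ring, which is the hard part. The Lewis-acidic tin salt and divalent palladium act on a 1,5-diene prone to transannular reactions. The reactive methylene lactone must then survive desilylation, esterification and an epoxidation whose site and face depend on ring conformation.
- Comparison: the chosen strategy gives up the one-step lactone but fixes the oxirane configuration from the C1 chloride and not from the ring, and makes the Michael acceptor last.

**Alternative 3: macro-alkylation at C2–C3.**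
- Disconnection: the doubly allylic C2–C3 bond.
- Forward key step: the bis-sulfone carbanion of open-chain bromide A7 (Cs2CO3, high dilution) displaces the allylic bromide to give ring A6.
- For: soft-carbanion alkylation is a proven, irreversible way to ten-membered rings. Both alkene geometries and the C6–C8 triad are set beforehand. On reliability of ring closure it is stronger than the chosen step.
- Against: the bond creates no stereocentre, and SN2′ attack competes. Two sulfones must be removed reductively next to an allylic system, which risks alkene migration. The oxirane still has to be introduced by a selective epoxidation, and the PMB and silyl groups add steps.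
- Comparison: the chosen strategy is shorter and couples ring closure with stereocontrolled oxirane formation. What it offers in place of the precedent is step economy and control of C1/C10 from an open-chain centre.

Key step: step 15

Assumption: the (2R,5R)-2,5-diphenylpyrrolidine catalyst is taken to deliver the (S)-chloride in step 3, as its shielding of the enamine face suggests; if the sense is the reverse, its mirror image is used.

## Route

Step 1
Reactants: 1 2-(3-chloropropyl)-1,3-dioxolane; 2 propyne
Product: 5 2-[(4Z)-5-iodo-4-methylpent-4-en-1-yl]-1,3-dioxolane, via Grignard reagent 3 (not isolated), via alkenylcopper 4 (not isolated)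
Conditions: Mg, THF, reflux; CuBr·SMe2, Et2O/Me2S, −45 °C; 2, −25 °C; I2, −50 → 0 °C
Reagents that add atoms: iodine, II
Why: Carbocupration of a terminal alkyne is a syn addition that puts the alkyl group and copper cis, and iodinolysis proceeds with retention, so the Z iodide should result.

Step 2
Reactants: 5 2-[(4Z)-5-iodo-4-methylpent-4-en-1-yl]-1,3-dioxolane
Product: 6 (5Z)-6-iodo-5-methylhex-5-enal
Conditions: 1 M HCl, THF, rt
Reagents that add atoms: water, O
Why: Acid-catalysed acetal hydrolysis; the vinyl iodide is inert to dilute acid.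

Step 3
Reactants: 6 (5Z)-6-iodo-5-methylhex-5-enal
Product: 7 (2S,5Z)-2-chloro-6-iodo-5-methylhex-5-enal
Conditions: NCS, (2R,5R)-2,5-diphenylpyrrolidine (10 mol %), CH2Cl2, 0 °C → rt; used crude
Reagents that add atoms: N-chlorosuccinimide, O=C1CCC(=O)N1Cl
Why: Enamine-catalysed α-chlorination of an aldehyde; the phenyl group next to the enamine carbon shields one face, so chlorine should enter from the other and give the S centre (C1 of the target skeleton).

Step 4
Reactants: 7 (2S,5Z)-2-chloro-6-iodo-5-methylhex-5-enal
Product: 8 (2R,3S,6Z)-3-chloro-7-iodo-6-methylhept-6-en-2-ol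
Conditions: MeMgBr, THF, −78 °C; aq. NH4Cl
Reagents that add atoms: methylmagnesium bromide, C[Mg]Br
Why: Grignard addition to an α-chloro aldehyde is fast at low temperature and removes the epimerisable aldehyde; the Cornforth arrangement should favour the anti chlorohydrin, and any C2 epimer is carried along because this carbinol is oxidised in step 14.

Step 5
Reactants: 8 (2R,3S,6Z)-3-chloro-7-iodo-6-methylhept-6-en-2-ol
Product: 9 {[(2R,3S,6Z)-3-chloro-7-iodo-6-methylhept-6-en-2-yl]oxy}triethylsilane
Conditions: TESCl, imidazole, CH2Cl2, 0 °C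
Reagents that add atoms: chlorotriethylsilane, CC[Si](Cl)(CC)CC
Why: Silylation of a secondary alcohol; imidazole is too weak a base to close the chlorohydrin to an oxirane.

Step 6
Reactants: 9 {[(2R,3S,6Z)-3-chloro-7-iodo-6-methylhept-6-en-2-yl]oxy}triethylsilane
Product: 11 (2Z,6S,7R)-6-chloro-3-methyl-7-[(triethylsilyl)oxy]oct-2-enal, via vinyllithium 10 (not isolated)
Conditions: t-BuLi (2.1 equiv), Et2O, −78 °C; DMF; aq. NH4Cl
Reagents that add atoms: N,N-dimethylformamide, CN(C)C=O
Why: Iodine–lithium exchange on a vinyl iodide is much faster than any reaction at the secondary chloride and retains the alkene geometry; formylation with DMF then gives the Z enal.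

Step 7
Reactants: 12 (4S)-4-benzyl-1,3-oxazolidin-2-one; 13 methyl 4-chloro-4-oxobutanoate
Product: 14 methyl 4-[(4S)-4-benzyl-2-oxo-1,3-oxazolidin-3-yl]-4-oxobutanoate
Conditions: Et3N, DMAP (cat.), CH2Cl2, 0 °C → rt
Reagents that add atoms: none
Why: N-acylation of the oxazolidinone by an acid chloride under nucleophilic catalysis.

Step 8
Reactants: 14 methyl 4-[(4S)-4-benzyl-2-oxo-1,3-oxazolidin-3-yl]-4-oxobutanoate; 11 (2Z,6S,7R)-6-chloro-3-methyl-7-[(triethylsilyl)oxy]oct-2-enal
Product: 16 methyl (3S,4R,5Z,9S,10R)-3-{[(4S)-4-benzyl-2-oxo-1,3-oxazolidin-3-yl]carbonyl}-9-chloro-4-hydroxy-6-methyl-10-[(triethylsilyl)oxy]undec-5-enoate, via boron enolate 15 (not isolated)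
Conditions: Bu2BOTf, i-Pr2NEt, CH2Cl2, −78 → 0 °C; 11, −78 → −20 °C; pH 7 buffer, MeOH, H2O2, 0 °C
Reagents that add atoms: none
Why: Evans syn-aldol reaction: the imide is enolised selectively over the ester to the Z boron enolate, and the Zimmerman–Traxler chair with the benzyl group turned away sets the 6R hydroxyl and the C7 centre (germacrane numbering) together.

Step 9
Reactants: 16 the syn-aldol adduct
Product: 17 the tert-butyldimethylsilyl ether of 16 at the C4 hydroxyl (C6 of the germacrane)
Conditions: TBSOTf, 2,6-lutidine, CH2Cl2, −78 °C, on crude 16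
Reagents that add atoms: tert-butyldimethylsilyl triflate, CC(C)(C)[Si](C)(C)OS(=O)(=O)C(F)(F)F
Why: Silyl triflate silylation is fast at −78 °C; it is run on the crude adduct so that the γ-hydroxy ester has no time to lactonise.

Step 10
Reactants: 17 the silylated imide
Product: 19 (2S,3R,4Z,8S,9R)-3-[(tert-butyldimethylsilyl)oxy]-8-chloro-2-(2-methoxy-2-oxoethyl)-5-methyl-9-[(triethylsilyl)oxy]dec-4-enoic acid, via peroxy acid 18 (not isolated)
Conditions: LiOH, H2O2, THF/H2O, 0 °C; Na2SO3; HCl to pH 4
Reagents that add atoms: hydrogen peroxide, OO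
Why: Hydroperoxide attacks the exocyclic imide carbonyl selectively and is not basic enough to hydrolyse the methyl ester or epimerise C7 at 0 °C; sulfite reduces the peroxy acid and the auxiliary 12 is recovered.

Step 11
Reactants: 19 the carboxylic acid
Product: 20 methyl (3S,4R,5Z,9S,10R)-4-[(tert-butyldimethylsilyl)oxy]-9-chloro-3-[methoxy(methyl)carbamoyl]-6-methyl-10-[(triethylsilyl)oxy]undec-5-enoate
Conditions: MeNHOMe·HCl, EDC·HCl, HOBt (cat.), i-Pr2NEt, CH2Cl2, 0 °C → rt
Reagents that add atoms: N,O-dimethylhydroxylamine hydrochloride, CNOC.Cl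
Why: Carbodiimide amide coupling through the active ester, which limits epimerisation at C7.

Step 12
Reactants: 20 the Weinreb amide
Product: 21 methyl (3S,4R,5Z,9S,10R)-3-(bromoacetyl)-4-[(tert-butyldimethylsilyl)oxy]-9-chloro-6-methyl-10-[(triethylsilyl)oxy]undec-5-enoate
Conditions: CH2Br2, MeLi·LiBr, THF/Et2O, −78 °C; aq. NH4Cl
Reagents that add atoms: dibromomethane, BrCBr
Why: Carbenoid homologation of a Weinreb amide: bromomethyllithium, made in the presence of the amide, adds to give a chelated tetrahedral adduct that releases the bromomethyl ketone only on work-up; the amide should react ahead of the methyl ester at −78 °C.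

Step 13
Reactants: 21 the bromomethyl ketone with both silyl ethers
Product: 22 methyl (3S,4R,5Z,9S,10R)-3-(bromoacetyl)-4-[(tert-butyldimethylsilyl)oxy]-9-chloro-10-hydroxy-6-methylundec-5-enoate
Conditions: PPTS, MeOH/CH2Cl2, 0 °C
Reagents that add atoms: none
Why: Acid-catalysed methanolysis removes the triethylsilyl ether much faster than the tert-butyldimethylsilyl ether; no amine is present that could alkylate the bromo ketone.

Step 14
Reactants: 22 the chlorohydrin
Product: 23 methyl (3S,4R,5Z,9S)-3-(bromoacetyl)-4-[(tert-butyldimethylsilyl)oxy]-9-chloro-6-methyl-10-oxoundec-5-enoate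
Conditions: DMP, NaHCO3, CH2Cl2, 0 °C → rt
Reagents that add atoms: none
Why: Dess–Martin oxidation under buffered, non-basic conditions gives the α-chloro methyl ketone without touching the C1 chloride centre; both C10 epimers of 22 converge here.

Step 15
Reactants: 23 the open-chain bromomethyl ketone/(S)-α-chloro methyl ketone
Product: 26 methyl [(1R,6R,7S,10R,4Z)-6-[(tert-butyldimethylsilyl)oxy]-1,10-epoxy-4,10-dimethyl-8-oxocyclodec-4-en-7-yl]acetate (germacrane numbering), via trivalent chromium enolate 24 (not isolated), via chlorohydrin alkoxide 25 (not isolated)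
Conditions: CrCl2 (4 equiv), THF, 0 °C → rt, 23 added over 10 h (2 mM final); then K2CO3, MeOH, 0 °C
Reagents that add atoms: none
Why: Proposed new method: divalent chromium abstracts bromine from the bromomethyl ketone in two one-electron steps and gives the trivalent chromium enolate 24, which is fixed at C9 and not basic enough to enolise C7 or the ester; the closest known reactions are chromium Reformatsky ring closures of α-bromo ketones onto aldehydes and Cornforth-controlled enolate additions to α-chloro ketones that are closed to oxiranes with base. C9 adds to the C10 ketone, which the α-chlorine makes the most electrophilic carbonyl in the molecule, and closes the ten-membered ring in a 10-(enolendo)-exo-trig mode; slow addition favours this over dimerisation and the Z C4=C5 alkene turns the chain back on itself. C10 is set by the C1 stereocentre: with C–Cl opposed to the carbonyl dipole the enolate enters past the C1 hydrogen, which gives the 10R chlorohydrin 25. Methanolic K2CO3 then frees the tertiary alkoxide from chromium, and it displaces chloride at C1 in a 3-exo-tet closure with inversion, so the (S)-chloride becomes the 1R oxirane carbon and the oxirane is trans. The step needs metal insertion at C–Br only, which the weaker C–Br bond, a temperature at or below room temperature and the absence of iodide should secure (iodide would exchange with the α-chloro ketone, racemise C1 and open it to reduction). It also needs oxirane closure ahead of retro-aldol cleavage and of enolisation towards C7 or C9; a tertiary β-chloro alkoxide closes much faster than a ketone is deprotonated, so the base stage is kept cold and short.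

Step 16
Reactants: 26 the ten-membered 8-ketone
Product: 28 (1R,6R,7S,10R,4Z)-1,10-epoxy-8-oxo-13-norgermacr-4-en-12,6-olide, via hydroxy ester 27 (not isolated)
Conditions: HF·pyridine, pyridine, THF, 0 °C → rt
Reagents that add atoms: none
Why: Buffered fluoride desilylation frees the C6 hydroxyl, which lactonises onto the γ-ester; C8 is still a ketone, so only the 6,12-lactone can form, and the buffer avoids both alkoxide (retro-aldol) and strong acid (oxirane opening).

Step 17
Reactants: 28 the keto lactone
Product: 29 (1R,6R,7R,8R,10R,4Z)-1,10-epoxy-8-hydroxy-13-norgermacr-4-en-12,6-olide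
Conditions: LiBH(s-Bu)3, THF, −78 °C; AcOH, −78 °C
Reagents that add atoms: none
Why: Bulky hydride reduction of a ketone in the presence of a lactone; attack anti to the C6 branch and past the C7 hydrogen (Felkin–Anh) should give the 8R alcohol, 1,3-anti to O6, and the cold acidic quench prevents translactonisation.

Step 18
Reactants: 30 angelic acid, (2Z)-2-methylbut-2-enoic acid
Product: 31 (2Z)-2-methylbut-2-en-1-ol
Conditions: LiAlH4, Et2O, 0 °C
Reagents that add atoms: none
Why: Hydride reduction of the acid to the allylic alcohol without change of alkene geometry.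

Step 19
Reactants: 31 (2Z)-2-methylbut-2-en-1-ol
Product: 32 [(2R,3S)-2,3-dimethyloxiran-2-yl]methanol
Conditions: Ti(Oi-Pr)4, D-(−)-diethyl tartrate, t-BuOOH, 4 Å MS, CH2Cl2, −20 °C
Reagents that add atoms: tert-butyl hydroperoxide, CC(C)(C)OO
Why: Sharpless asymmetric epoxidation; the L-(+)-tartrate gives 2S epoxy alcohols, so the D-(−)-ester should give the 2R,3S isomer needed here, and the Z alkene fixes the cis relation of C1 and the C3 methyl.

Step 20
Reactants: 32 [(2R,3S)-2,3-dimethyloxiran-2-yl]methanol
Product: 33 (2S,3S)-2,3-dimethyloxirane-2-carboxylic acid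
Conditions: TEMPO (cat.), PhI(OAc)2, MeCN/H2O, rt
Reagents that add atoms: water, O
Why: Oxoammonium oxidation of the primary alcohol through the aldehyde hydrate to the acid under near-neutral conditions that spare the oxirane; the C2 descriptor changes from R to S only because the CIP priorities change.

Step 21
Reactants: 29 the hydroxy lactone; 33 (2S,3S)-2,3-dimethyloxirane-2-carboxylic acid
Product: 35 (1R,6R,7R,8R,10R,4Z)-1,10-epoxy-8-{[(2S,3S)-2,3-dimethyloxiran-2-yl]carbonyloxy}-13-norgermacr-4-en-12,6-olide, via mixed anhydride 34 (not isolated)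
Conditions: 2,4,6-trichlorobenzoyl chloride, Et3N, THF; then 29, DMAP, toluene, rt
Reagents that add atoms: none
Why: Yamaguchi esterification couples hindered acids with hindered secondary alcohols; the acid has no α-hydrogen and cannot epimerise, and C8 reacts with retention.

Step 22
Reactants: 35 the C8 ester
Product: 37 the 13-(dimethylamino)-11,13-dihydro derivative of 39 (C11 epimers), via lithium enolate 36 (not isolated)
Conditions: LDA, THF, −78 °C; CH2=NMe2+ I−, −78 → 0 °C
Reagents that add atoms: N,N-dimethylmethyleneiminium iodide, C=[N+](C)C.[I-]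
Why: Mannich reaction of a lactone enolate with Eschenmoser's salt; C11 carries the only acidic hydrogens, and the new C11 centre is removed in the next step.

Step 23
Reactants: 37 the Mannich base
Product: 39 (1R,6R,7R,8R,10R,4Z)-1,10-epoxy-8-{[(2S,3S)-2,3-dimethyloxiran-2-yl]carbonyloxy}germacra-4,11(13)-dien-12,6-olide, via ammonium iodide 38 (not isolated)
Conditions: MeI, CH2Cl2/MeOH, rt; aq. NaHCO3, rt
Reagents that add atoms: none
Why: Quaternisation followed by E1cB elimination of trimethylamine under bicarbonate, which is too mild to open the oxiranes or add to the new methylene lactone.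

## Compound list

1 | 2-(3-chloropropyl)-1,3-dioxolane | ClCCCC1OCCO1 | starting material
2 | propyne | CC#C | starting material
3 | [3-(1,3-dioxolan-2-yl)propyl]magnesium chloride | Cl[Mg]CCCC1OCCO1 | intermediate (not isolated)
4 | (Z)-[5-(1,3-dioxolan-2-yl)-2-methylpent-1-en-1-yl]copper | [Cu]/C=C(/C)CCCC1OCCO1 | intermediate (not isolated)
5 | 2-[(4Z)-5-iodo-4-methylpent-4-en-1-yl]-1,3-dioxolane | I/C=C(/C)CCCC1OCCO1 | intermediate
6 | (5Z)-6-iodo-5-methylhex-5-enal | I/C=C(/C)CCCC=O | intermediate
7 | (2S,5Z)-2-chloro-6-iodo-5-methylhex-5-enal | I/C=C(/C)CC[C@H](Cl)C=O | intermediate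
8 | (2R,3S,6Z)-3-chloro-7-iodo-6-methylhept-6-en-2-ol | I/C=C(/C)CC[C@H](Cl)[C@@H](C)O | intermediate
9 | {[(2R,3S,6Z)-3-chloro-7-iodo-6-methylhept-6-en-2-yl]oxy}triethylsilane | I/C=C(/C)CC[C@H](Cl)[C@@H](C)O[Si](CC)(CC)CC | intermediate
10 | vinyllithium from 9 (lithium in place of iodine) | [Li]/C=C(/C)CC[C@H](Cl)[C@@H](C)O[Si](CC)(CC)CC | intermediate (not isolated)
11 | (2Z,6S,7R)-6-chloro-3-methyl-7-[(triethylsilyl)oxy]oct-2-enal | O=C/C=C(/C)CC[C@H](Cl)[C@@H](C)O[Si](CC)(CC)CC | intermediate
12 | (4S)-4-benzyl-1,3-oxazolidin-2-one | O=C1OC[C@H](Cc2ccccc2)N1 | starting material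
13 | methyl 4-chloro-4-oxobutanoate | COC(=O)CCC(Cl)=O | starting material
14 | methyl 4-[(4S)-4-benzyl-2-oxo-1,3-oxazolidin-3-yl]-4-oxobutanoate | COC(=O)CCC(=O)N1[C@@H](Cc2ccccc2)COC1=O | intermediate
15 | Z dibutylboron enolate of 14 | COC(=O)C/C=C(\OB(CCCC)CCCC)N1[C@@H](Cc2ccccc2)COC1=O | intermediate (not isolated)
16 | methyl (3S,4R,5Z,9S,10R)-3-{[(4S)-4-benzyl-2-oxo-1,3-oxazolidin-3-yl]carbonyl}-9-chloro-4-hydroxy-6-methyl-10-[(triethylsilyl)oxy]undec-5-enoate | O=C(N1[C@@H](Cc2ccccc2)COC1=O)[C@@H](CC(=O)OC)[C@H](O)/C=C(/C)CC[C@H](Cl)[C@@H](C)O[Si](CC)(CC)CC | intermediate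
17 | 4-O-tert-butyldimethylsilyl ether of 16 | O=C(N1[C@@H](Cc2ccccc2)COC1=O)[C@@H](CC(=O)OC)[C@H](O[Si](C)(C)C(C)(C)C)/C=C(/C)CC[C@H](Cl)[C@@H](C)O[Si](CC)(CC)CC | intermediate
18 | peroxy acid corresponding to 19 | OOC(=O)[C@@H](CC(=O)OC)[C@H](O[Si](C)(C)C(C)(C)C)/C=C(/C)CC[C@H](Cl)[C@@H](C)O[Si](CC)(CC)CC | intermediate (not isolated)
19 | (2S,3R,4Z,8S,9R)-3-[(tert-butyldimethylsilyl)oxy]-8-chloro-2-(2-methoxy-2-oxoethyl)-5-methyl-9-[(triethylsilyl)oxy]dec-4-enoic acid | OC(=O)[C@@H](CC(=O)OC)[C@H](O[Si](C)(C)C(C)(C)C)/C=C(/C)CC[C@H](Cl)[C@@H](C)O[Si](CC)(CC)CC | intermediate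
20 | methyl (3S,4R,5Z,9S,10R)-4-[(tert-butyldimethylsilyl)oxy]-9-chloro-3-[methoxy(methyl)carbamoyl]-6-methyl-10-[(triethylsilyl)oxy]undec-5-enoate | CON(C)C(=O)[C@@H](CC(=O)OC)[C@H](O[Si](C)(C)C(C)(C)C)/C=C(/C)CC[C@H](Cl)[C@@H](C)O[Si](CC)(CC)CC | intermediate
21 | methyl (3S,4R,5Z,9S,10R)-3-(bromoacetyl)-4-[(tert-butyldimethylsilyl)oxy]-9-chloro-6-methyl-10-[(triethylsilyl)oxy]undec-5-enoate | BrCC(=O)[C@@H](CC(=O)OC)[C@H](O[Si](C)(C)C(C)(C)C)/C=C(/C)CC[C@H](Cl)[C@@H](C)O[Si](CC)(CC)CC | intermediate
22 | methyl (3S,4R,5Z,9S,10R)-3-(bromoacetyl)-4-[(tert-butyldimethylsilyl)oxy]-9-chloro-10-hydroxy-6-methylundec-5-enoate | BrCC(=O)[C@@H](CC(=O)OC)[C@H](O[Si](C)(C)C(C)(C)C)/C=C(/C)CC[C@H](Cl)[C@@H](C)O | intermediate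
23 | methyl (3S,4R,5Z,9S)-3-(bromoacetyl)-4-[(tert-butyldimethylsilyl)oxy]-9-chloro-6-methyl-10-oxoundec-5-enoate | BrCC(=O)[C@@H](CC(=O)OC)[C@H](O[Si](C)(C)C(C)(C)C)/C=C(/C)CC[C@H](Cl)C(C)=O | intermediate
24 | trivalent chromium enolate of 23 (O–CrCl2 on C8, C8=C9) | C=C(O[Cr](Cl)Cl)[C@@H](CC(=O)OC)[C@H](O[Si](C)(C)C(C)(C)C)/C=C(/C)CC[C@H](Cl)C(C)=O | intermediate (not isolated)
25 | ten-membered (1S,10R)-chlorohydrin, C10 alkoxide on trivalent chromium | COC(=O)C[C@@H]1C(=O)C[C@@](C)(O[Cr](Cl)Cl)[C@@H](Cl)CC/C(C)=C\[C@H]1O[Si](C)(C)C(C)(C)C | intermediate (not isolated)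
26 | methyl [(1R,6R,7S,10R,4Z)-6-[(tert-butyldimethylsilyl)oxy]-1,10-epoxy-4,10-dimethyl-8-oxocyclodec-4-en-7-yl]acetate (germacrane numbering) | COC(=O)C[C@@H]1C(=O)C[C@@]2(C)O[C@@H]2CC/C(C)=C\[C@H]1O[Si](C)(C)C(C)(C)C | intermediate
27 | 6-hydroxy analogue of 26 | COC(=O)C[C@@H]1C(=O)C[C@@]2(C)O[C@@H]2CC/C(C)=C\[C@H]1O | intermediate (not isolated)
28 | (1R,6R,7S,10R,4Z)-1,10-epoxy-8-oxo-13-norgermacr-4-en-12,6-olide | C1C(=O)O[C@@H]2/C=C(/C)CC[C@H]3O[C@]3(C)CC(=O)[C@@H]12 | intermediate
29 | (1R,6R,7R,8R,10R,4Z)-1,10-epoxy-8-hydroxy-13-norgermacr-4-en-12,6-olide | C1C(=O)O[C@@H]2/C=C(/C)CC[C@H]3O[C@]3(C)C[C@@H](O)[C@@H]12 | intermediate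
30 | angelic acid, (2Z)-2-methylbut-2-enoic acid | C/C=C(/C)C(=O)O | starting material
31 | (2Z)-2-methylbut-2-en-1-ol | C/C=C(/C)CO | intermediate
32 | [(2R,3S)-2,3-dimethyloxiran-2-yl]methanol | OC[C@@]1(C)O[C@H]1C | intermediate
33 | (2S,3S)-2,3-dimethyloxirane-2-carboxylic acid | OC(=O)[C@@]1(C)O[C@H]1C | intermediate
34 | mixed anhydride of 33 with 2,4,6-trichlorobenzoic acid | O=C(OC(=O)c1c(Cl)cc(Cl)cc1Cl)[C@@]1(C)O[C@H]1C | intermediate (not isolated)
35 | (1R,6R,7R,8R,10R,4Z)-1,10-epoxy-8-{[(2S,3S)-2,3-dimethyloxiran-2-yl]carbonyloxy}-13-norgermacr-4-en-12,6-olide | C1C(=O)O[C@@H]2/C=C(/C)CC[C@H]3O[C@]3(C)C[C@@H](OC(=O)[C@@]3(C)O[C@H]3C)[C@@H]12 | intermediate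
36 | lithium enolate of lactone 35 | C1=C(O[Li])O[C@@H]2/C=C(/C)CC[C@H]3O[C@]3(C)C[C@@H](OC(=O)[C@@]3(C)O[C@H]3C)[C@@H]12 | intermediate (not isolated)
37 | 13-(dimethylamino)-11,13-dihydro derivative of 39 (C11 epimers) | CN(C)CC1C(=O)O[C@@H]2/C=C(/C)CC[C@H]3O[C@]3(C)C[C@@H](OC(=O)[C@@]3(C)O[C@H]3C)[C@@H]12 | intermediate
38 | trimethylammonium iodide from 37 | C[N+](C)(C)CC1C(=O)O[C@@H]2/C=C(/C)CC[C@H]3O[C@]3(C)C[C@@H](OC(=O)[C@@]3(C)O[C@H]3C)[C@@H]12.[I-] | intermediate (not isolated)
39 | (1R,6R,7R,8R,10R,4Z)-1,10-epoxy-8-{[(2S,3S)-2,3-dimethyloxiran-2-yl]carbonyloxy}germacra-4,11(13)-dien-12,6-olide | C=C1C(=O)O[C@@H]2/C=C(/C)CC[C@H]3O[C@]3(C)C[C@@H](OC(=O)[C@@]3(C)O[C@H]3C)[C@@H]12 | target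

## Step count and least certain steps

Total: 23 steps. Longest linear sequence: 19 steps (1–6, 8–17, 21–23); steps 7 and 18–20 are side branches.

**Step 15 (key step).** The most likely failures are simple reduction or intermolecular reaction of the chromium enolate instead of ring closure, because ketones are slow acceptors for chromium enolates and the ten-membered ring is strained. Attack on the wrong face of C10 is also possible if the ring transition state overrides the Cornforth preference, as is retro-aldol cleavage during the base stage.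
Fallback (sets out from 9 and 14, comes back at 26): the C9–C10 bond and the oxirane are made between two molecules by known chemistry, and the ring is closed afterwards at C4=C5 by metathesis.
- Iodine–lithium exchange on 9 and protonation give the isopropenyl silyl ether F1, which is desilylated to chlorohydrin F2 and oxidised to the (S)-chloro ketone F3.
- Imide 14 is taken through the operations of steps 8 to 11 with acrolein in place of 11 (aldol adduct F4, silyl ether F5, acid F6, Weinreb amide F7), and MeMgBr converts F7 into methyl ketone F8.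
- The kinetic lithium enolate of F8 (LDA, −78 °C) is added to F3. The Cornforth-controlled chlorohydrin alkoxide closes to the oxirane on warming and gives the open-chain diene F9.
- Ring-closing metathesis of F9 with the second-generation Grubbs catalyst at high dilution closes the ten-membered ring at C4=C5, where the medium ring favours the Z alkene, and returns 26.

**Step 17.** Hydride may enter from the other face of C8, because in the medium ring the two faces are distinguished by ring conformation and not only by the open-chain Felkin preference; enolisation of the β-acyloxy ketone is a lesser risk.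
Fallback (sets out from 28, comes back at 35): if the reduction gives the 8S alcohol F10, it is esterified with acid 33 under Mitsunobu conditions (PPh3, diisopropyl azodicarboxylate), which inverts C8 and gives 35 directly.

**Step 12.** The carbenoid may attack the methyl ester as well as the Weinreb amide, or decompose before it adds, because both carbonyls are electrophilic and bromomethyllithium is short-lived.
Fallback (sets out from 19, comes back at 21): acid 19 is activated as its mixed carbonic anhydride (isobutyl chloroformate, N-methylmorpholine) and treated with diazomethane to give diazoketone F11. Brief treatment with HBr at −20 °C then gives 21; the ester is inert throughout. If the acid also removes the triethylsilyl group, the product is 22 and step 13 is saved.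

**Step 16.** The oxirane, which is β,γ to the ketone and transannular to C4=C5, may open under the acidic fluoride, or the freed β-hydroxy ketone may dehydrate or undergo retro-aldol cleavage before it lactonises.
Fallback (sets out from 21, comes back at 28): the lactone is closed before the ring. Aqueous HF in MeCN removes both silyl groups of 21 to give diol F12, which lactonises in the flask to bromoacetyl lactone F13. Dess–Martin oxidation gives the chloro ketone F14, and the chromium cascade of step 15 applied to F14 gives 28 directly. C7 epimerisation is then harmless, since the trans lactone is the stable isomer.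

**Step 22.** The lactone enolate may attack the neighbouring C8 ester (acyl transfer through a five-membered transition state), or the amide base may open an oxirane.
Fallback (sets out from 29, comes back at 39): the classical order is used. Alcohol 29 is protected as triethylsilyl ether F15, the Mannich reaction gives F16, and quaternisation with elimination gives methylene lactone F17. Buffered desilylation frees alcohol F18, which is esterified with 33 under the conditions of step 21 to give 39.

## Further compounds

F1 | step 15 | {[(2R,3S)-3-chloro-6-methylhept-6-en-2-yl]oxy}triethylsilane | C=C(C)CC[C@H](Cl)[C@@H](C)O[Si](CC)(CC)CC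
F2 | step 15 | (2R,3S)-3-chloro-6-methylhept-6-en-2-ol | C=C(C)CC[C@H](Cl)[C@@H](C)O
F3 | step 15 | (3S)-3-chloro-6-methylhept-6-en-2-one | C=C(C)CC[C@H](Cl)C(C)=O
F4 | step 15 | methyl (3S,4R)-3-{[(4S)-4-benzyl-2-oxo-1,3-oxazolidin-3-yl]carbonyl}-4-hydroxyhex-5-enoate | O=C(N1[C@@H](Cc2ccccc2)COC1=O)[C@@H](CC(=O)OC)[C@H](O)C=C
F5 | step 15 | 4-O-tert-butyldimethylsilyl ether of F4 | O=C(N1[C@@H](Cc2ccccc2)COC1=O)[C@@H](CC(=O)OC)[C@H](O[Si](C)(C)C(C)(C)C)C=C
F6 | step 15 | (2S,3R)-3-[(tert-butyldimethylsilyl)oxy]-2-(2-methoxy-2-oxoethyl)pent-4-enoic acid | OC(=O)[C@@H](CC(=O)OC)[C@H](O[Si](C)(C)C(C)(C)C)C=C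
F7 | step 15 | N-methoxy-N-methylamide of F6 | CON(C)C(=O)[C@@H](CC(=O)OC)[C@H](O[Si](C)(C)C(C)(C)C)C=C
F8 | step 15 | methyl (3S,4R)-3-acetyl-4-[(tert-butyldimethylsilyl)oxy]hex-5-enoate | CC(=O)[C@@H](CC(=O)OC)[C@H](O[Si](C)(C)C(C)(C)C)C=C
F9 | step 15 | open-chain epoxy ketone: methyl (3S,4R)-4-[(tert-butyldimethylsilyl)oxy]-3-{[(2R,3R)-2-methyl-3-(3-methylbut-3-en-1-yl)oxiran-2-yl]acetyl}hex-5-enoate | COC(=O)C[C@H](C(=O)C[C@@]1(C)O[C@@H]1CCC(C)=C)[C@H](O[Si](C)(C)C(C)(C)C)C=C
F10 | step 17 | 8S epimer of 29 | C1C(=O)O[C@@H]2/C=C(/C)CC[C@H]3O[C@]3(C)C[C@H](O)[C@@H]12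
F11 | step 12 | diazomethyl ketone from 19 | [N-]=[N+]=CC(=O)[C@@H](CC(=O)OC)[C@H](O[Si](C)(C)C(C)(C)C)/C=C(/C)CC[C@H](Cl)[C@@H](C)O[Si](CC)(CC)CC
F12 | step 16 | doubly desilylated 21 (4,10-diol) | BrCC(=O)[C@@H](CC(=O)OC)[C@H](O)/C=C(/C)CC[C@H](Cl)[C@@H](C)O
F13 | step 16 | trans-4-(bromoacetyl)-5-[(1Z,5S,6R)-5-chloro-6-hydroxy-2-methylhept-1-en-1-yl]oxolan-2-one | O=C1C[C@H](C(=O)CBr)[C@@H](/C=C(/C)CC[C@H](Cl)[C@@H](C)O)O1
F14 | step 16 | trans-4-(bromoacetyl)-5-[(1Z,5S)-5-chloro-2-methyl-6-oxohept-1-en-1-yl]oxolan-2-one | O=C1C[C@H](C(=O)CBr)[C@@H](/C=C(/C)CC[C@H](Cl)C(C)=O)O1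
F15 | step 22 | 8-O-triethylsilyl ether of 29 | C1C(=O)O[C@@H]2/C=C(/C)CC[C@H]3O[C@]3(C)C[C@@H](O[Si](CC)(CC)CC)[C@@H]12
F16 | step 22 | 11-[(dimethylamino)methyl] derivative of F15 (C11 epimers) | CN(C)CC1C(=O)O[C@@H]2/C=C(/C)CC[C@H]3O[C@]3(C)C[C@@H](O[Si](CC)(CC)CC)[C@@H]12
F17 | step 22 | 8-O-triethylsilyl α-methylene lactone | C=C1C(=O)O[C@@H]2/C=C(/C)CC[C@H]3O[C@]3(C)C[C@@H](O[Si](CC)(CC)CC)[C@@H]12
F18 | step 22 | (1R,6R,7R,8R,10R,4Z)-1,10-epoxy-8-hydroxygermacra-4,11(13)-dien-12,6-olide | C=C1C(=O)O[C@@H]2/C=C(/C)CC[C@H]3O[C@]3(C)C[C@@H](O)[C@@H]12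
A1 | alternative 1 | open-chain dienol with Z C4=C5, E C1=C10, 6R carbinol, C9 silyl ether, C12 PMB ether and C8 1,3-dithiane | CC(C)(C)[Si](C)(C)OC/C(C)=C/CC/C(C)=C\[C@@H](O)[C@H](CCOCc1ccc(OC)cc1)C1SCCCS1
A2 | alternative 1 | (2S)-2-(1,3-dithian-2-yl)-4-[(4-methoxybenzyl)oxy]butanal | O=C[C@H](CCOCc1ccc(OC)cc1)C1SCCCS1
A3 | alternative 1 | [(3E)-5-[(tert-butyldimethylsilyl)oxy]-4-methylpent-3-en-1-yl]copper | [Cu]CC/C=C(\C)CO[Si](C)(C)C(C)(C)C
A4 | alternative 2 | α-methylene 6,12-lactone with C8 silyl ether and E C1=C10 | C=C1C(=O)O[C@@H]2/C=C(/C)CC/C=C(\C)C[C@@H](O[Si](C)(C)C(C)(C)C)[C@@H]12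
A5 | alternative 2 | ten-membered 1(10)E,4Z-dienol with trans C6 hydroxyl and C7 ethynyl groups and C8 silyl ether | C#C[C@H]1[C@H](O)/C=C(/C)CC/C=C(\C)C[C@H]1O[Si](C)(C)C(C)(C)C
A6 | alternative 3 | ten-membered 4Z,1(10)E-diene with C2 bis-sulfone, C6 silyl ether, C7 methoxycarbonylmethyl and C8 PMB ether | C1/C(C)=C\[C@@H](O[Si](C)(C)C(C)(C)C)[C@H](CC(=O)OC)[C@H](OCc2ccc(OC)cc2)C/C(C)=C/C1(S(=O)(=O)c1ccccc1)S(=O)(=O)c1ccccc1
A7 | alternative 3 | open-chain allylic bromide with terminal bis(phenylsulfonyl)methyl group | BrC/C(C)=C\[C@@H](O[Si](C)(C)C(C)(C)C)[C@H](CC(=O)OC)[C@H](OCc1ccc(OC)cc1)C/C(C)=C/C(S(=O)(=O)c1ccccc1)S(=O)(=O)c1ccccc1
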